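## Retrosynthetic overview

1. (5S)-14 ⇐ arene 13: the only stereocenter (C5) is made last, by enantioselective palladium-mediated transfer of the prenyl group from O8 to C5, which dearomatises ring A.
2. 13 ⇐ 11: ring B (the pyran) is closed at O1–C8a by two-electron oxidation of the C6 phenol; the C2 carbinol oxygen adds to C8a and ring A rearomatises.
3. Enabling feature: in ring A, C8a is the one carbon without a substituent, para to the C6 oxygen and ortho to the C8 oxygen (1,2,4-trioxygenated ring), so phenol oxidation places the positive charge there, and the cis C3=C4 bond holds the C2–O over it.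
4. 11 ⇐ 5: O6 and O8 enter as two C–F bonds ortho to the C7 ketone and are exchanged in order by SNAr (prenyloxide, then hydroxide); C2–C4 come from 2-methylbut-3-yn-2-ol (Sonogashira, then Z-selective semihydrogenation).
5. Ring order: ring A is bought as the benzene ring of 1, ring B is formed in step 7, ring A is dearomatised in step 8.

Key step: step 7

Assumption: the (R,R)-ligand in step 8 is taken to give the (5S) product; if the first run shows the opposite sense, the (S,S)-ligand is used with no other change.
Remark: 14 is the 6-oxo-8-hydroxy tautomer written in the target SMILES; the enolised β-triketone is one compound, whichever oxygen carries the proton.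

## Route

Step 1
Reactants: 1 1-bromo-3,5-difluoro-2-iodobenzene; 2 methylzinc chloride
Product: 3 1-bromo-3,5-difluoro-2-methylbenzene
Conditions: Pd(PPh3)4 (3 mol %), THF, 25 to 50 °C
Reagents that add atoms: none
Why: Negishi coupling in which zerovalent palladium inserts into the C–I bond far faster than into the C–Br bond, so only the iodide should be exchanged for methyl.

Step 2
Reactants: 3 1-bromo-3,5-difluoro-2-methylbenzene; 4 N-methoxy-N-methyl-3-phenylpropanamide
Product: 5 1-(4-bromo-2,6-difluoro-3-methylphenyl)-3-phenylpropan-1-one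
Conditions: LiN(iPr)2 (1.05 equiv), THF, −78 °C; then 4, −78 to 0 °C; H2O
Reagents that add atoms: none
Why: Directed ortho-lithiation removes the proton flanked by both fluorines (the most acidic C–H), and the aryllithium is acylated once because the chelated adduct of the N-methoxy-N-methylamide does not collapse before work-up.

Step 3
Reactants: 5 1-(4-bromo-2,6-difluoro-3-methylphenyl)-3-phenylpropan-1-one; 6 2-methylbut-3-yn-2-ol
Product: 7 1-[2,6-difluoro-4-(3-hydroxy-3-methylbut-1-yn-1-yl)-3-methylphenyl]-3-phenylpropan-1-one
Conditions: PdCl2(PPh3)2 (2 mol %), CuI (4 mol %), Et3N, THF, 50 °C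
Reagents that add atoms: none
Why: Sonogashira coupling of an electron-poor aryl bromide, run with a tertiary amine so that the activated ortho fluorines are not displaced by the base.

Step 4
Reactants: 7 1-[2,6-difluoro-4-(3-hydroxy-3-methylbut-1-yn-1-yl)-3-methylphenyl]-3-phenylpropan-1-one
Product: 8 1-{2,6-difluoro-4-[(1Z)-3-hydroxy-3-methylbut-1-en-1-yl]-3-methylphenyl}-3-phenylpropan-1-one
Conditions: H2 (1 atm), Pd/CaCO3 poisoned with Pb(OAc)2, quinoline, EtOAc, 20 °C
Reagents that add atoms: none
Why: Lindlar semihydrogenation adds H2 syn on the poisoned palladium surface and should stop at the (Z)-alkene, the geometry that later lets the carbinol oxygen reach C8a; the C–F bonds and the ketone are inert.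

Step 5
Reactants: 8 1-{2,6-difluoro-4-[(1Z)-3-hydroxy-3-methylbut-1-en-1-yl]-3-methylphenyl}-3-phenylpropan-1-one; 9 3-methylbut-2-en-1-ol
Product: 10 1-{2-fluoro-4-[(1Z)-3-hydroxy-3-methylbut-1-en-1-yl]-3-methyl-6-[(3-methylbut-2-en-1-yl)oxy]phenyl}-3-phenylpropan-1-one
Conditions: KOtBu (1.1 equiv), 9 as co-solvent, THF, 0 °C
Reagents that add atoms: none
Why: SNAr (addition–elimination) ortho to the ketone, in which the fluorine without a methyl neighbour is the less hindered and should be displaced first, while the alcoholic medium keeps the ketone from resting as its unreactive enolate.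

Step 6
Reactants: 10 1-{2-fluoro-4-[(1Z)-3-hydroxy-3-methylbut-1-en-1-yl]-3-methyl-6-[(3-methylbut-2-en-1-yl)oxy]phenyl}-3-phenylpropan-1-one
Product: 11 1-{2-hydroxy-4-[(1Z)-3-hydroxy-3-methylbut-1-en-1-yl]-3-methyl-6-[(3-methylbut-2-en-1-yl)oxy]phenyl}-3-phenylpropan-1-one
Conditions: KOH (6 equiv), DMSO–H2O (5:1), 70 °C; then dilute acid
Reagents that add atoms: potassium hydroxide, [K+].[OH-]
Why: Second SNAr ortho to the ketone, in which the small hydroxide ion displaces the remaining, methyl-flanked fluoride, and the phenoxide formed shields the ring from further attack; the prenyl ether and the (Z)-allylic carbinol are stable to aqueous base.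

Step 7
Reactants: 11 1-{2-hydroxy-4-[(1Z)-3-hydroxy-3-methylbut-1-en-1-yl]-3-methyl-6-[(3-methylbut-2-en-1-yl)oxy]phenyl}-3-phenylpropan-1-one
Product: 13 1-{6-hydroxy-2,2,5-trimethyl-8-[(3-methylbut-2-en-1-yl)oxy]-2H-chromen-7-yl}-3-phenylpropan-1-one, via 8aH-dienone 12 (not isolated)
Conditions: PhI(OAc)2 (1.0 equiv, slow addition), NaHCO3, (CF3)2CHOH–CH2Cl2 (1:4), −20 °C
Reagents that add atoms: none
Why: The C6 phenol exchanges onto trivalent iodine and loss of PhI takes two electrons out of ring A, which puts the positive charge para to O6 on C8a, the only unsubstituted ring carbon; the C2 carbinol oxygen, held over C8a by the cis alkene, adds there to give the 8aH-dienone 12, and loss of the C8a proton restores the arene as 13. The closest known reaction type is the PhI(OAc)2 oxidation of para-unsubstituted phenols in alcohols, whose first stage is this same para C–O bond formation, together with the oxidative cyclo-etherification of phenols that carry a tethered alcohol. The pyran closes by a 6-endo attack of oxygen on the C4a=C8a edge of the oxidised ring, a geometry that the (Z)-alkene enforces and the (E)-isomer could not reach. No stereocenter survives, because C8a of 12 becomes sp2 again. Two selectivities are needed: C8a over C5, secured by the para preference of phenol oxidation and by C5 carrying methyl (a substituted ortho carbon that could not rearomatise); and a single oxidation, secured by one equivalent of oxidant at low temperature in a buffered, poorly nucleophilic medium, where 13 has no internal nucleophile left to trap a second oxidation.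

Step 8
Reactants: 13 1-{6-hydroxy-2,2,5-trimethyl-8-[(3-methylbut-2-en-1-yl)oxy]-2H-chromen-7-yl}-3-phenylpropan-1-one
Product: 14 (5S)-8-hydroxy-2,2,5-trimethyl-5-(3-methylbut-2-en-1-yl)-7-(3-phenylpropanoyl)-2H-chromen-6(5H)-one
Conditions: Pd2(dba)3·CHCl3 (2.5 mol %), (R,R)-N,N′-(cyclohexane-1,2-diyl)bis[2-(diphenylphosphanyl)benzamide] (7.5 mol %), CH2Cl2, 25 °C
Reagents that add atoms: none
Why: Asymmetric Tsuji–Trost allylic alkylation run as an O-to-C prenyl transfer, in which zerovalent palladium ionises the aryl prenyl ether to a π-prenyl palladium cation and the ring A phenoxide, the phenoxide is alkylated at the unsubstituted allyl terminus by C5 (para to O8 and already methylated, as in the gem-dialkylation of acylphloroglucinols), O-alkylation is reversible while C-alkylation is not, and the chiral pocket of the ligand selects the face of C5 and so sets the (5S) quaternary center.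

## Compound list

1 | 1-bromo-3,5-difluoro-2-iodobenzene | Fc1cc(F)c(I)c(Br)c1 | starting material
2 | methylzinc chloride | C[Zn]Cl | starting material
3 | 1-bromo-3,5-difluoro-2-methylbenzene | Cc1c(F)cc(F)cc1Br | intermediate
4 | N-methoxy-N-methyl-3-phenylpropanamide | CON(C)C(=O)CCc1ccccc1 | starting material
5 | 1-(4-bromo-2,6-difluoro-3-methylphenyl)-3-phenylpropan-1-one | Cc1c(Br)cc(F)c(C(=O)CCc2ccccc2)c1F | intermediate
6 | 2-methylbut-3-yn-2-ol | CC(C)(O)C#C | starting material
7 | 1-[2,6-difluoro-4-(3-hydroxy-3-methylbut-1-yn-1-yl)-3-methylphenyl]-3-phenylpropan-1-one | Cc1c(C#CC(C)(C)O)cc(F)c(C(=O)CCc2ccccc2)c1F | intermediate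
8 | 1-{2,6-difluoro-4-[(1Z)-3-hydroxy-3-methylbut-1-en-1-yl]-3-methylphenyl}-3-phenylpropan-1-one | Cc1c(/C=C\C(C)(C)O)cc(F)c(C(=O)CCc2ccccc2)c1F | intermediate
9 | 3-methylbut-2-en-1-ol | CC(C)=CCO | starting material
10 | 1-{2-fluoro-4-[(1Z)-3-hydroxy-3-methylbut-1-en-1-yl]-3-methyl-6-[(3-methylbut-2-en-1-yl)oxy]phenyl}-3-phenylpropan-1-one | Cc1c(/C=C\C(C)(C)O)cc(OCC=C(C)C)c(C(=O)CCc2ccccc2)c1F | intermediate
11 | 1-{2-hydroxy-4-[(1Z)-3-hydroxy-3-methylbut-1-en-1-yl]-3-methyl-6-[(3-methylbut-2-en-1-yl)oxy]phenyl}-3-phenylpropan-1-one | Cc1c(/C=C\C(C)(C)O)cc(OCC=C(C)C)c(C(=O)CCc2ccccc2)c1O | intermediate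
12 | 2,2,5-trimethyl-8-[(3-methylbut-2-en-1-yl)oxy]-7-(3-phenylpropanoyl)-2H-chromen-6(8aH)-one (8aH-dienone, not isolated) | O=C1C(C)=C2C=CC(C)(C)OC2C(OCC=C(C)C)=C1C(=O)CCc1ccccc1 | intermediate
13 | 1-{6-hydroxy-2,2,5-trimethyl-8-[(3-methylbut-2-en-1-yl)oxy]-2H-chromen-7-yl}-3-phenylpropan-1-one | Cc1c(O)c(C(=O)CCc2ccccc2)c(OCC=C(C)C)c2OC(C)(C)C=Cc12 | intermediate
14 | (5S)-8-hydroxy-2,2,5-trimethyl-5-(3-methylbut-2-en-1-yl)-7-(3-phenylpropanoyl)-2H-chromen-6(5H)-one | CC(C)=CC[C@]1(C)C(=O)C(C(=O)CCc2ccccc2)=C(O)C2=C1C=CC(C)(C)O2 | target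

## Step count and risks

Total step count: 8. Longest linear sequence: 8 steps (1 to 14).

Steps most likely to fail:

Step 7 (key step). The risk is further oxidation of the product, a para-alkoxyphenol that is more electron-rich than its precursor, or capture of the oxidised ring at the methyl-bearing C5 instead of C8a. The fallback makes the same O1–C8a bond without an oxidant acting on the product. It sets out from 11: N-bromosuccinimide (1.0 equiv, CH2Cl2–MeCN, −78 °C) should brominate the only ring C–H, para to the free phenol, to give 1-{3-bromo-6-hydroxy-4-[(1Z)-3-hydroxy-3-methylbut-1-en-1-yl]-5-methyl-2-[(3-methylbut-2-en-1-yl)oxy]phenyl}-3-phenylpropan-1-one F1. An Ullmann-type intramolecular O-arylation (CuI, 3,4,7,8-tetramethyl-1,10-phenanthroline, Cs2CO3, toluene, 90 °C) should then close the pyran and come back to the route at 13.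

Step 8. The risk is sluggish ionisation of the trisubstituted aryl prenyl ether by zerovalent palladium, or poor facial selectivity at C5. The fallback sets out from 13 and uses the thermal aromatic Claisen–Cope (para-Claisen) rearrangement (N,N-diethylaniline, 150 °C): a [3,3] shift of the prenyl group from O8 to an ortho carbon is followed by a Cope shift to C5. This should give racemic 8-hydroxy-2,2,5-trimethyl-5-(3-methylbut-2-en-1-yl)-7-(3-phenylpropanoyl)-2H-chromen-6(5H)-one F2, which is resolved by preparative chromatography on a chiral stationary phase and comes back to the route at 14.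

Step 5. The risk is incomplete discrimination between the two ortho fluorines and a second substitution by excess alkoxide. The fallback sets out from 8 and uses hydroxide first (KOH, DMSO–H2O, 60 °C), which can substitute only once because the phenoxide formed deactivates the ring. This should give 1-{2-fluoro-6-hydroxy-4-[(1Z)-3-hydroxy-3-methylbut-1-en-1-yl]-3-methylphenyl}-3-phenylpropan-1-one F3. Williamson O-alkylation of the phenol (prenyl bromide, K2CO3, acetone) then comes back to the route at 10.

Further compounds
F1 | step 7 | 1-{3-bromo-6-hydroxy-4-[(1Z)-3-hydroxy-3-methylbut-1-en-1-yl]-5-methyl-2-[(3-methylbut-2-en-1-yl)oxy]phenyl}-3-phenylpropan-1-one | Cc1c(/C=C\C(C)(C)O)c(Br)c(OCC=C(C)C)c(C(=O)CCc2ccccc2)c1O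
F2 | step 8 | racemic 8-hydroxy-2,2,5-trimethyl-5-(3-methylbut-2-en-1-yl)-7-(3-phenylpropanoyl)-2H-chromen-6(5H)-one | CC(C)=CCC1(C)C(=O)C(C(=O)CCc2ccccc2)=C(O)C2=C1C=CC(C)(C)O2
F3 | step 5 | 1-{2-fluoro-6-hydroxy-4-[(1Z)-3-hydroxy-3-methylbut-1-en-1-yl]-3-methylphenyl}-3-phenylpropan-1-one | Cc1c(/C=C\C(C)(C)O)cc(O)c(C(=O)CCc2ccccc2)c1F
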